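## Retrosynthetic overview

- The target is traced back, through protecting-group removal, acetylation, oxidation of CH2OH to CO2H, Wittig installation of the enone and O-methylation, to a ring A phenol that already carries ring B.
- The strategy rests on the substitution pattern of ring A: the oxygen-bearing C2 lies between C1 (carboxyl carbon) and C3 (side chain), the aryloxy carbon C6 is next to C1, and C4 and C5 are CH. This is the 2-substituted 3-aryloxy-6-alkylphenol that a vinylketene and an alkynyl ether deliver.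
- Ring A is disconnected at C1–C2 and C5–C6 ((2+2) step), C2–C3 (6-electron closure) and C4–C5 (Wolff shift). This gives a diazo enone (C2–C5 and the stereocentre, from L-leucic acid) and an aryl alkynyl ether (C1, C6 and ring B, from creosol and trichloroethylene).
- Ring order: ring B is bought as creosol; ring A is the only ring formed, in step 12.

Key step: step 12

Assumption: ring A is numbered C1 (carboxyl-bearing), C2 (OMe), C3 (side chain), C4, C5 (CH), C6 (aryloxy); the stereocentre of the target is (S) and maps onto C2 of L-leucic acid with unchanged descriptor; reagents written over the arrows are taken as purchased.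

## Route

Step 1
Reactants: 1 (S)-2-hydroxy-4-methylpentanoic acid (L-leucic acid)
Product: 2 methyl (S)-2-hydroxy-4-methylpentanoate
Conditions: MeOH, H2SO4 (cat.), reflux
Reagents that add atoms: methanol, CO
Why: Fischer esterification, which does not touch the stereocentre.

Step 2
Reactants: 2 methyl (S)-2-hydroxy-4-methylpentanoate
Product: 3 methyl (S)-4-methyl-2-(triisopropylsilyloxy)pentanoate
Conditions: TIPSOTf, 2,6-lutidine, CH2Cl2, 0 °C to rt
Reagents that add atoms: triisopropylsilyl trifluoromethanesulfonate, CC(C)[Si](OS(=O)(=O)C(F)(F)F)(C(C)C)C(C)C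
Why: O-silylation of a secondary alcohol with a silyl triflate and a hindered base; the bulky silyl ether later survives base, acid, light and oxidants.

Step 3
Reactants: 3 methyl (S)-4-methyl-2-(triisopropylsilyloxy)pentanoate
Product: 5 (S,E)-7-methyl-5-(triisopropylsilyloxy)oct-3-en-2-one, via aldehyde 4 (not isolated)
Conditions: i-Bu2AlH, CH2Cl2, −78 °C; MeOH; then Ph3P=CHC(O)CH3, −78 °C to rt
Reagents that add atoms: 1-(triphenylphosphoranylidene)propan-2-one, CC(=O)C=P(c1ccccc1)(c1ccccc1)c1ccccc1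
Why: One-pot half-reduction of the ester and Wittig olefination with a stabilised ylide, which should be E-selective; trapping the alpha-silyloxy aldehyde as it is released guards against epimerisation.

Step 4
Reactants: 5 (S,E)-7-methyl-5-(triisopropylsilyloxy)oct-3-en-2-one
Product: 7 (S,E)-1-diazo-7-methyl-5-(triisopropylsilyloxy)oct-3-en-2-one, via trifluoroacetyl diketone 6 (not isolated)
Conditions: LiN(SiMe3)2, THF, −78 °C; CF3CO2CH2CF3; then 4-acetamidobenzenesulfonyl azide, Et3N, H2O, MeCN, rt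
Reagents that add atoms: 4-acetamidobenzenesulfonyl azide, CC(=O)Nc1ccc(cc1)S(=O)(=O)N=[N+]=[N-]; 2,2,2-trifluoroethyl trifluoroacetate, O=C(OCC(F)(F)F)C(F)(F)F (its acyl group is in 6 only)
Why: Detrifluoroacetylative diazo transfer (Claisen trifluoroacetylation of the kinetic methyl enolate, then Regitz-type transfer with loss of the trifluoroacetyl group); kinetic deprotonation at CH3 leaves the gamma stereocentre alone.

Step 5
Reactants: 8 2-methoxy-4-methylphenol (creosol)
Product: 9 2-hydroxy-3-methoxy-5-methylbenzaldehyde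
Conditions: (CH2O)n, MgCl2, Et3N, MeCN, reflux
Reagents that add atoms: paraformaldehyde (as formaldehyde), C=O
Why: Magnesium phenoxide-directed ortho-formylation (Casnati–Skattebøl reaction); only one position ortho to the hydroxyl is free.

Step 6
Reactants: 9 2-hydroxy-3-methoxy-5-methylbenzaldehyde
Product: 10 2,3-dihydroxy-5-methylbenzaldehyde
Conditions: BBr3, CH2Cl2, −78 to 0 °C; aqueous work-up
Reagents that add atoms: none
Why: Lewis acid cleavage of the aryl methyl ether, standard for ortho-vanillin-type substrates.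

Step 7
Reactants: 10 2,3-dihydroxy-5-methylbenzaldehyde
Product: 11 2-hydroxy-3-(4-methoxybenzyloxy)-5-methylbenzaldehyde
Conditions: NaH (2.2 equiv), DMSO, rt; then 4-methoxybenzyl chloride (1.0 equiv)
Reagents that add atoms: 4-methoxybenzyl chloride, COc1ccc(CCl)cc1
Why: Williamson etherification of the dianion, in which the 3-phenoxide (not conjugated to and not chelated by the formyl group) is the more nucleophilic oxygen and should be alkylated selectively.

Step 8
Reactants: 11 2-hydroxy-3-(4-methoxybenzyloxy)-5-methylbenzaldehyde; 12 trichloroethylene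
Product: 13 2-[(E)-1,2-dichlorovinyloxy]-3-(4-methoxybenzyloxy)-5-methylbenzaldehyde
Conditions: K2CO3, DMF, 70 °C
Reagents that add atoms: none
Why: Base-mediated trans addition of the phenoxide to dichloroacetylene formed in situ from trichloroethylene gives the (E)-1,2-dichlorovinyl ether; the non-enolisable aldehyde tolerates carbonate.

Step 9
Reactants: 13 2-[(E)-1,2-dichlorovinyloxy]-3-(4-methoxybenzyloxy)-5-methylbenzaldehyde
Product: 14 2-{2-[(E)-1,2-dichlorovinyloxy]-3-(4-methoxybenzyloxy)-5-methylphenyl}-1,3-dioxolane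
Conditions: HOCH2CH2OH, PPTS (cat.), benzene, reflux (Dean–Stark)
Reagents that add atoms: ethylene glycol, OCCO
Why: Acid-catalysed acetalisation with azeotropic water removal; PPTS is too weak to cleave the aryl 4-methoxybenzyl ether or hydrolyse the electron-poor dichlorovinyl ether.

Step 10
Reactants: 14 2-{2-[(E)-1,2-dichlorovinyloxy]-3-(4-methoxybenzyloxy)-5-methylphenyl}-1,3-dioxolane
Product: 17 3-[2-(1,3-dioxolan-2-yl)-6-(4-methoxybenzyloxy)-4-methylphenoxy]prop-2-yn-1-ol, via chloroalkyne 15 (not isolated), via lithium acetylide 16 (not isolated)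
Conditions: n-BuLi (2.3 equiv), THF, −78 to −40 °C; then (CH2O)n, −40 °C to rt; aq. NH4Cl
Reagents that add atoms: paraformaldehyde (as formaldehyde), C=O; n-butyllithium, [Li]CCCC (lithium in 16 only)
Why: Dichlorovinyl ether route to ynol ethers: dehydrochlorination to the chloroalkyne, chlorine–lithium exchange, then 1,2-addition of the lithium aryloxyacetylide to formaldehyde; acetal and ethers are inert to n-BuLi at low temperature.

Step 11
Reactants: 17 3-[2-(1,3-dioxolan-2-yl)-6-(4-methoxybenzyloxy)-4-methylphenoxy]prop-2-yn-1-ol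
Product: 18 tert-butyl{3-[2-(1,3-dioxolan-2-yl)-6-(4-methoxybenzyloxy)-4-methylphenoxy]prop-2-ynyloxy}dimethylsilane
Conditions: TBSCl, imidazole, DMF, 0 °C to rt
Reagents that add atoms: tert-butyldimethylsilyl chloride, CC(C)(C)[Si](C)(C)Cl
Why: Standard silylation of a primary alcohol, which removes the last free hydroxyl that could add to a ketene.

Step 12
Reactants: 7 (S,E)-1-diazo-7-methyl-5-(triisopropylsilyloxy)oct-3-en-2-one; 18 tert-butyl{3-[2-(1,3-dioxolan-2-yl)-6-(4-methoxybenzyloxy)-4-methylphenoxy]prop-2-ynyloxy}dimethylsilane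
Product: 23 2-(tert-butyldimethylsilyloxymethyl)-3-[2-(1,3-dioxolan-2-yl)-6-(4-methoxybenzyloxy)-4-methylphenoxy]-6-[(1S)-3-methyl-1-(triisopropylsilyloxy)butyl]phenol, via vinylketene 19 (not isolated), via vinylcyclobutenone 20 (not isolated), via dienylketene 21 (not isolated), via cyclohexadienone 22 (not isolated)
Conditions: 7 (1.3 equiv), hν (350 nm lamps, Pyrex), degassed ClCH2CH2Cl, rt; then toluene, 90 °C
Reagents that add atoms: none
Why: Light expels N2 from 7 and the alkenyl group shifts to the carbene carbon (photo-Wolff rearrangement, making C4–C5) to give vinylketene 19, whose carbonyl carbon is attacked by the oxygen-free alkyne carbon of 18 in a regioselective (2+2) cycloaddition (C1–C2 and C5–C6) that gives 4-alkenylcyclobutenone 20. Warming opens 20 by conrotatory 4-electron electrocyclic cleavage to dienylketene 21, and ring A closes by disrotatory 6-electron electrocyclisation of the ketene carbon onto the alkene terminus (C2–C3), after which dienone 22 tautomerises to phenol 23. This is the diazo ketone version of the Danheiser benzannulation, established for alkoxy- and siloxyalkynes; the aryl alkynyl ether belongs to the same class, has a somewhat weaker donor oxygen and, lacking a hydrogen beta to oxygen, cannot fragment by retro-ene loss of an alkene on heating. No stereocentre is created in 23: the sp3 ring carbons of 20 and 22 disappear on aromatisation, and the (S) centre stays outside the reacting array (allylic in 7, benzylic in 23). The step needs regiocontrol in the (2+2) event, which the polarisation of the ynol ether provides (its CH2OTBS-bearing carbon is the nucleophile and ends up next to the phenol carbon), and chemoselectivity for the alkyne, which is secured by having every hydroxyl silylated or benzylated and the aldehyde as its acetal; irradiation above 300 nm leaves the aryl ethers unexcited.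

Step 13
Reactants: 23 2-(tert-butyldimethylsilyloxymethyl)-3-[2-(1,3-dioxolan-2-yl)-6-(4-methoxybenzyloxy)-4-methylphenoxy]-6-[(1S)-3-methyl-1-(triisopropylsilyloxy)butyl]phenol
Product: 24 tert-butyl({6-[2-(1,3-dioxolan-2-yl)-6-(4-methoxybenzyloxy)-4-methylphenoxy]-2-methoxy-3-[(1S)-3-methyl-1-(triisopropylsilyloxy)butyl]phenyl}methoxy)dimethylsilane
Conditions: MeI, K2CO3, DMF, rt to 40 °C
Reagents that add atoms: iodomethane, CI
Why: Williamson O-methylation of the only free hydroxyl, a 2,6-disubstituted phenol.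

Step 14
Reactants: 24 tert-butyl({6-[2-(1,3-dioxolan-2-yl)-6-(4-methoxybenzyloxy)-4-methylphenoxy]-2-methoxy-3-[(1S)-3-methyl-1-(triisopropylsilyloxy)butyl]phenyl}methoxy)dimethylsilane
Product: 25 2-{2-(hydroxymethyl)-3-methoxy-4-[(1S)-3-methyl-1-(triisopropylsilyloxy)butyl]phenoxy}-3-(4-methoxybenzyloxy)-5-methylbenzaldehyde
Conditions: 1 M aq. HCl, THF, 0 °C to rt
Reagents that add atoms: water, O
Why: Dilute aqueous acid hydrolyses the aryl dioxolane and the primary TBS ether, while the hindered secondary TIPS ether and the aryl 4-methoxybenzyl ether are stable to it.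

Step 15
Reactants: 25 2-{2-(hydroxymethyl)-3-methoxy-4-[(1S)-3-methyl-1-(triisopropylsilyloxy)butyl]phenoxy}-3-(4-methoxybenzyloxy)-5-methylbenzaldehyde
Product: 26 (E)-4-[2-{2-(hydroxymethyl)-3-methoxy-4-[(1S)-3-methyl-1-(triisopropylsilyloxy)butyl]phenoxy}-3-(4-methoxybenzyloxy)-5-methylphenyl]but-3-en-2-one
Conditions: Ph3P=CHC(O)CH3, toluene, 90 °C
Reagents that add atoms: 1-(triphenylphosphoranylidene)propan-2-one, CC(=O)C=P(c1ccccc1)(c1ccccc1)c1ccccc1
Why: Wittig olefination of an aromatic aldehyde with a stabilised ylide, which should give the (E)-enone and tolerates the free benzylic alcohol.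

Step 16
Reactants: 26 (E)-4-[2-{2-(hydroxymethyl)-3-methoxy-4-[(1S)-3-methyl-1-(triisopropylsilyloxy)butyl]phenoxy}-3-(4-methoxybenzyloxy)-5-methylphenyl]but-3-en-2-one
Product: 27 2-methoxy-6-{2-(4-methoxybenzyloxy)-4-methyl-6-[(E)-3-oxobut-1-enyl]phenoxy}-3-[(1S)-3-methyl-1-(triisopropylsilyloxy)butyl]benzaldehyde
Conditions: Dess–Martin periodinane, NaHCO3, CH2Cl2, 0 °C to rt
Reagents that add atoms: none
Why: Dess–Martin oxidation of a hindered primary benzylic alcohol to the aldehyde without touching the enone or the ethers.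

Step 17
Reactants: 27 2-methoxy-6-{2-(4-methoxybenzyloxy)-4-methyl-6-[(E)-3-oxobut-1-enyl]phenoxy}-3-[(1S)-3-methyl-1-(triisopropylsilyloxy)butyl]benzaldehyde
Product: 28 2-methoxy-6-{2-(4-methoxybenzyloxy)-4-methyl-6-[(E)-3-oxobut-1-enyl]phenoxy}-3-[(1S)-3-methyl-1-(triisopropylsilyloxy)butyl]benzoic acid
Conditions: NaClO2, NaH2PO4, 2-methyl-2-butene, t-BuOH/H2O, rt
Reagents that add atoms: sodium chlorite, [Na+].[O-]Cl=O
Why: Pinnick oxidation of the aldehyde to the acid; the alkene scavenger removes hypochlorous acid before it can chlorinate the arenes or the enone.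

Step 18
Reactants: 28 2-methoxy-6-{2-(4-methoxybenzyloxy)-4-methyl-6-[(E)-3-oxobut-1-enyl]phenoxy}-3-[(1S)-3-methyl-1-(triisopropylsilyloxy)butyl]benzoic acid
Product: 29 3-[(1S)-1-hydroxy-3-methylbutyl]-2-methoxy-6-{2-(4-methoxybenzyloxy)-4-methyl-6-[(E)-3-oxobut-1-enyl]phenoxy}benzoic acid
Conditions: Bu4NF (3 equiv), THF, 0 °C to rt; aq. NH4Cl
Reagents that add atoms: none
Why: Fluoride-mediated cleavage of the Si–O bond, which leaves the C–O bond and hence the (S) configuration intact; lactonisation is impossible because acid and carbinol are meta to each other.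

Step 19
Reactants: 29 3-[(1S)-1-hydroxy-3-methylbutyl]-2-methoxy-6-{2-(4-methoxybenzyloxy)-4-methyl-6-[(E)-3-oxobut-1-enyl]phenoxy}benzoic acid
Product: 31 3-[(1S)-1-acetoxy-3-methylbutyl]-2-methoxy-6-{2-(4-methoxybenzyloxy)-4-methyl-6-[(E)-3-oxobut-1-enyl]phenoxy}benzoic acid, via mixed anhydride 30 (not isolated)
Conditions: Ac2O, pyridine, DMAP (cat.), CH2Cl2, rt; then aq. NaHCO3, THF, rt
Reagents that add atoms: acetic anhydride, CC(=O)OC(C)=O
Why: DMAP-catalysed O-acetylation of the secondary alcohol with retention; the acid is transiently converted into the acetic mixed anhydride, which water attacks at the unhindered acetyl carbonyl to return the acid.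

Step 20
Reactants: 31 3-[(1S)-1-acetoxy-3-methylbutyl]-2-methoxy-6-{2-(4-methoxybenzyloxy)-4-methyl-6-[(E)-3-oxobut-1-enyl]phenoxy}benzoic acid
Product: 32 3-[(1S)-1-acetoxy-3-methylbutyl]-6-{2-hydroxy-4-methyl-6-[(E)-3-oxobut-1-enyl]phenoxy}-2-methoxybenzoic acid (target)
Conditions: DDQ (1.3 equiv), CH2Cl2/pH 7 phosphate buffer, 0 °C to rt
Reagents that add atoms: none
Why: Oxidative cleavage of the 4-methoxybenzyl ether by DDQ (hydride abstraction at the benzylic CH2, hydrolysis of the oxocarbenium ion) under near-neutral conditions that the acetate, enone and acid should tolerate.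

## Compound list

1 | (S)-2-hydroxy-4-methylpentanoic acid (L-leucic acid) | CC(C)C[C@H](O)C(=O)O | starting material
2 | methyl (S)-2-hydroxy-4-methylpentanoate | CC(C)C[C@H](O)C(=O)OC | intermediate
3 | methyl (S)-4-methyl-2-(triisopropylsilyloxy)pentanoate | CC(C)C[C@H](O[Si](C(C)C)(C(C)C)C(C)C)C(=O)OC | intermediate
4 | (S)-4-methyl-2-(triisopropylsilyloxy)pentanal | CC(C)C[C@H](O[Si](C(C)C)(C(C)C)C(C)C)C=O | intermediate (not isolated)
5 | (S,E)-7-methyl-5-(triisopropylsilyloxy)oct-3-en-2-one | CC(=O)/C=C/[C@H](CC(C)C)O[Si](C(C)C)(C(C)C)C(C)C | intermediate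
6 | (S,E)-1,1,1-trifluoro-9-methyl-7-(triisopropylsilyloxy)dec-5-ene-2,4-dione | O=C(CC(=O)/C=C/[C@H](CC(C)C)O[Si](C(C)C)(C(C)C)C(C)C)C(F)(F)F | intermediate (not isolated)
7 | (S,E)-1-diazo-7-methyl-5-(triisopropylsilyloxy)oct-3-en-2-one | [N-]=[N+]=CC(=O)/C=C/[C@H](CC(C)C)O[Si](C(C)C)(C(C)C)C(C)C | intermediate
8 | 2-methoxy-4-methylphenol (creosol) | COc1cc(C)ccc1O | starting material
9 | 2-hydroxy-3-methoxy-5-methylbenzaldehyde | COc1cc(C)cc(C=O)c1O | intermediate
10 | 2,3-dihydroxy-5-methylbenzaldehyde | Cc1cc(O)c(O)c(C=O)c1 | intermediate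
11 | 2-hydroxy-3-(4-methoxybenzyloxy)-5-methylbenzaldehyde | COc1ccc(COc2cc(C)cc(C=O)c2O)cc1 | intermediate
12 | trichloroethylene | ClC=C(Cl)Cl | starting material
13 | 2-[(E)-1,2-dichlorovinyloxy]-3-(4-methoxybenzyloxy)-5-methylbenzaldehyde | COc1ccc(COc2cc(C)cc(C=O)c2O/C(Cl)=C\Cl)cc1 | intermediate
14 | 2-{2-[(E)-1,2-dichlorovinyloxy]-3-(4-methoxybenzyloxy)-5-methylphenyl}-1,3-dioxolane | COc1ccc(COc2cc(C)cc(C3OCCO3)c2O/C(Cl)=C\Cl)cc1 | intermediate
15 | 2-[2-(chloroethynyloxy)-3-(4-methoxybenzyloxy)-5-methylphenyl]-1,3-dioxolane | ClC#COc1c(OCc2ccc(OC)cc2)cc(C)cc1C1OCCO1 | intermediate (not isolated)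
16 | lithium [2-(1,3-dioxolan-2-yl)-6-(4-methoxybenzyloxy)-4-methylphenoxy]ethynide | [Li]C#COc1c(OCc2ccc(OC)cc2)cc(C)cc1C1OCCO1 | intermediate (not isolated)
17 | 3-[2-(1,3-dioxolan-2-yl)-6-(4-methoxybenzyloxy)-4-methylphenoxy]prop-2-yn-1-ol | OCC#COc1c(OCc2ccc(OC)cc2)cc(C)cc1C1OCCO1 | intermediate
18 | tert-butyl{3-[2-(1,3-dioxolan-2-yl)-6-(4-methoxybenzyloxy)-4-methylphenoxy]prop-2-ynyloxy}dimethylsilane | CC(C)(C)[Si](C)(C)OCC#COc1c(OCc2ccc(OC)cc2)cc(C)cc1C1OCCO1 | intermediate
19 | (3E,5S)-7-methyl-5-(triisopropylsilyloxy)octa-1,3-dien-1-one (vinylketene) | O=C=C/C=C/[C@H](CC(C)C)O[Si](C(C)C)(C(C)C)C(C)C | intermediate (not isolated)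
20 | 2-(tert-butyldimethylsilyloxymethyl)-3-[2-(1,3-dioxolan-2-yl)-6-(4-methoxybenzyloxy)-4-methylphenoxy]-4-[(1E,3S)-5-methyl-3-(triisopropylsilyloxy)hex-1-enyl]cyclobut-2-en-1-one (both C4 epimers) | O=C1C(CO[Si](C)(C)C(C)(C)C)=C(Oc2c(OCc3ccc(OC)cc3)cc(C)cc2C2OCCO2)C1/C=C/[C@H](CC(C)C)O[Si](C(C)C)(C(C)C)C(C)C | intermediate (not isolated)
21 | (5E,7S)-2-(tert-butyldimethylsilyloxymethyl)-3-[2-(1,3-dioxolan-2-yl)-6-(4-methoxybenzyloxy)-4-methylphenoxy]-9-methyl-7-(triisopropylsilyloxy)deca-1,3,5-trien-1-one, ketene carbon cis to C5 across C3=C4 (dienylketene) | O=C=C(CO[Si](C)(C)C(C)(C)C)/C(Oc1c(OCc2ccc(OC)cc2)cc(C)cc1C1OCCO1)=C\C=C\[C@H](CC(C)C)O[Si](C(C)C)(C(C)C)C(C)C | intermediate (not isolated)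
22 | 2-(tert-butyldimethylsilyloxymethyl)-3-[2-(1,3-dioxolan-2-yl)-6-(4-methoxybenzyloxy)-4-methylphenoxy]-6-[(1S)-3-methyl-1-(triisopropylsilyloxy)butyl]cyclohexa-2,4-dien-1-one (both C6 epimers) | O=C1C(CO[Si](C)(C)C(C)(C)C)=C(Oc2c(OCc3ccc(OC)cc3)cc(C)cc2C2OCCO2)C=CC1[C@H](CC(C)C)O[Si](C(C)C)(C(C)C)C(C)C | intermediate (not isolated)
23 | 2-(tert-butyldimethylsilyloxymethyl)-3-[2-(1,3-dioxolan-2-yl)-6-(4-methoxybenzyloxy)-4-methylphenoxy]-6-[(1S)-3-methyl-1-(triisopropylsilyloxy)butyl]phenol | Oc1c([C@H](CC(C)C)O[Si](C(C)C)(C(C)C)C(C)C)ccc(Oc2c(OCc3ccc(OC)cc3)cc(C)cc2C2OCCO2)c1CO[Si](C)(C)C(C)(C)C | intermediate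
24 | tert-butyl({6-[2-(1,3-dioxolan-2-yl)-6-(4-methoxybenzyloxy)-4-methylphenoxy]-2-methoxy-3-[(1S)-3-methyl-1-(triisopropylsilyloxy)butyl]phenyl}methoxy)dimethylsilane | COc1c([C@H](CC(C)C)O[Si](C(C)C)(C(C)C)C(C)C)ccc(Oc2c(OCc3ccc(OC)cc3)cc(C)cc2C2OCCO2)c1CO[Si](C)(C)C(C)(C)C | intermediate
25 | 2-{2-(hydroxymethyl)-3-methoxy-4-[(1S)-3-methyl-1-(triisopropylsilyloxy)butyl]phenoxy}-3-(4-methoxybenzyloxy)-5-methylbenzaldehyde | COc1c([C@H](CC(C)C)O[Si](C(C)C)(C(C)C)C(C)C)ccc(Oc2c(OCc3ccc(OC)cc3)cc(C)cc2C=O)c1CO | intermediate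
26 | (E)-4-[2-{2-(hydroxymethyl)-3-methoxy-4-[(1S)-3-methyl-1-(triisopropylsilyloxy)butyl]phenoxy}-3-(4-methoxybenzyloxy)-5-methylphenyl]but-3-en-2-one | COc1c([C@H](CC(C)C)O[Si](C(C)C)(C(C)C)C(C)C)ccc(Oc2c(OCc3ccc(OC)cc3)cc(C)cc2/C=C/C(C)=O)c1CO | intermediate
27 | 2-methoxy-6-{2-(4-methoxybenzyloxy)-4-methyl-6-[(E)-3-oxobut-1-enyl]phenoxy}-3-[(1S)-3-methyl-1-(triisopropylsilyloxy)butyl]benzaldehyde | COc1c([C@H](CC(C)C)O[Si](C(C)C)(C(C)C)C(C)C)ccc(Oc2c(OCc3ccc(OC)cc3)cc(C)cc2/C=C/C(C)=O)c1C=O | intermediate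
28 | 2-methoxy-6-{2-(4-methoxybenzyloxy)-4-methyl-6-[(E)-3-oxobut-1-enyl]phenoxy}-3-[(1S)-3-methyl-1-(triisopropylsilyloxy)butyl]benzoic acid | COc1c([C@H](CC(C)C)O[Si](C(C)C)(C(C)C)C(C)C)ccc(Oc2c(OCc3ccc(OC)cc3)cc(C)cc2/C=C/C(C)=O)c1C(=O)O | intermediate
29 | 3-[(1S)-1-hydroxy-3-methylbutyl]-2-methoxy-6-{2-(4-methoxybenzyloxy)-4-methyl-6-[(E)-3-oxobut-1-enyl]phenoxy}benzoic acid | COc1c([C@H](CC(C)C)O)ccc(Oc2c(OCc3ccc(OC)cc3)cc(C)cc2/C=C/C(C)=O)c1C(=O)O | intermediate
30 | acetic 3-[(1S)-1-acetoxy-3-methylbutyl]-2-methoxy-6-{2-(4-methoxybenzyloxy)-4-methyl-6-[(E)-3-oxobut-1-enyl]phenoxy}benzoic anhydride | COc1c([C@H](CC(C)C)OC(C)=O)ccc(Oc2c(OCc3ccc(OC)cc3)cc(C)cc2/C=C/C(C)=O)c1C(=O)OC(C)=O | intermediate (not isolated)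
31 | 3-[(1S)-1-acetoxy-3-methylbutyl]-2-methoxy-6-{2-(4-methoxybenzyloxy)-4-methyl-6-[(E)-3-oxobut-1-enyl]phenoxy}benzoic acid | COc1c([C@H](CC(C)C)OC(C)=O)ccc(Oc2c(OCc3ccc(OC)cc3)cc(C)cc2/C=C/C(C)=O)c1C(=O)O | intermediate
32 | 3-[(1S)-1-acetoxy-3-methylbutyl]-6-{2-hydroxy-4-methyl-6-[(E)-3-oxobut-1-enyl]phenoxy}-2-methoxybenzoic acid | COc1c([C@H](CC(C)C)OC(C)=O)ccc(Oc2c(O)cc(C)cc2/C=C/C(C)=O)c1C(=O)O | target

## Step count

Total: 20 steps. Longest linear sequence: 16 steps (steps 5 to 20, from creosol); the leucic acid branch (steps 1 to 4) joins at step 12.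

## Steps most likely to fail

**Step 12.** Capture of the short-lived vinylketene by a crowded aryloxyalkyne, whose oxygen donates less than that of an alkyl or silyl ynol ether, may be slower than ketene dimerisation and than O-acylation of the product phenol by the ketene. The fallback sets out from 7 and returns at 25. It uses the proven siloxyalkyne class and makes the diaryl ether afterwards by nucleophilic aromatic substitution.
- tert-Butyldimethyl(prop-2-ynyloxy)silane is deprotonated (n-BuLi), the acetylide is oxidised to the ynolate with t-BuOOLi, and TIPSOTf gives tert-butyldimethyl{[3-(triisopropylsilyloxy)prop-2-ynyl]oxy}silane F1.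
- Irradiation of 7 with F1 as in step 12 should give 2-(tert-butyldimethylsilyloxymethyl)-6-[(1S)-3-methyl-1-(triisopropylsilyloxy)butyl]-3-(triisopropylsilyloxy)phenol F2.
- MeI and K2CO3 give its methyl ether, tert-butyl({2-methoxy-3-[(1S)-3-methyl-1-(triisopropylsilyloxy)butyl]-6-(triisopropylsilyloxy)phenyl}methoxy)dimethylsilane F3.
- One equivalent of Bu4NF at −20 °C cleaves only the aryl silyl ether, giving 2-(tert-butyldimethylsilyloxymethyl)-3-methoxy-4-[(1S)-3-methyl-1-(triisopropylsilyloxy)butyl]phenol F4.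
- The electrophile comes from 2-fluoro-5-methylphenol: 4-methoxybenzyl chloride and K2CO3 give 1-fluoro-2-(4-methoxybenzyloxy)-4-methylbenzene F5; lithiation next to fluorine (n-BuLi, PMDTA, THF, −78 °C) and a DMF quench give 2-fluoro-3-(4-methoxybenzyloxy)-5-methylbenzaldehyde F6.
- Displacement of fluoride from F6 by the phenoxide of F4 (Cs2CO3, DMF, 90 °C) gives 2-{2-(tert-butyldimethylsilyloxymethyl)-3-methoxy-4-[(1S)-3-methyl-1-(triisopropylsilyloxy)butyl]phenoxy}-3-(4-methoxybenzyloxy)-5-methylbenzaldehyde F7.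
- 1 M aqueous HCl in THF removes the TBS group of F7 and gives 25.

**Step 10.** Competing ortho- or benzylic metalation next to the ether and acetal oxygens, incomplete chlorine–lithium exchange, sluggish capture of the acetylide by polymeric formaldehyde, or hydration of the hydroxymethyl ynol ether on work-up may erode the alkyne. The fallback sets out from 11 and returns at 18; it replaces steps 8 to 11 and uses no organolithium reagent.
- 11 is acetalised (ethylene glycol, PPTS, benzene, reflux) to 2-(1,3-dioxolan-2-yl)-6-(4-methoxybenzyloxy)-4-methylphenol F8.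
- (tert-Butyldimethylsilyloxy)acetaldehyde is converted with CBr4 and PPh3 (first stage of the Corey–Fuchs reaction) into tert-butyl[(3,3-dibromoprop-2-enyl)oxy]dimethylsilane F9.
- Copper-catalysed C–O coupling of F8 with F9 (CuI, 2,2'-bipyridine, K3PO4, toluene, 110 °C) should give tert-butyl{[(Z)-3-bromo-3-[2-(1,3-dioxolan-2-yl)-6-(4-methoxybenzyloxy)-4-methylphenoxy]prop-2-enyl]oxy}dimethylsilane F10 (geometry of no consequence).
- Dehydrobromination of F10 with KOt-Bu in dioxane gives 18.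

**Step 20.** Oxidative debenzylation of the aryl ether may be slow, and during a long exposure DDQ or the acidic hydroquinone may attack the electron-rich product phenol or solvolyse the activated benzylic acetate. The fallback sets out from 28 and returns at 32. It removes the 4-methoxybenzyl group before the acetate exists and ends with a mild chemoselective deacetylation.
- DDQ in wet CH2Cl2 on 28 gives 6-{2-hydroxy-4-methyl-6-[(E)-3-oxobut-1-enyl]phenoxy}-2-methoxy-3-[(1S)-3-methyl-1-(triisopropylsilyloxy)butyl]benzoic acid F11.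
- Bu4NF gives 6-{2-hydroxy-4-methyl-6-[(E)-3-oxobut-1-enyl]phenoxy}-3-[(1S)-1-hydroxy-3-methylbutyl]-2-methoxybenzoic acid F12.
- Ac2O, pyridine and DMAP, with a bicarbonate work-up, give 6-{2-acetoxy-4-methyl-6-[(E)-3-oxobut-1-enyl]phenoxy}-3-[(1S)-1-acetoxy-3-methylbutyl]-2-methoxybenzoic acid F13.
- NaHCO3 in methanol at rt should cleave only the aryl acetate of F13 and give 32.

## Further compounds

F1 | step 12 | tert-butyldimethyl{[3-(triisopropylsilyloxy)prop-2-ynyl]oxy}silane | CC(C)(C)[Si](C)(C)OCC#CO[Si](C(C)C)(C(C)C)C(C)C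
F2 | step 12 | 2-(tert-butyldimethylsilyloxymethyl)-6-[(1S)-3-methyl-1-(triisopropylsilyloxy)butyl]-3-(triisopropylsilyloxy)phenol | Oc1c([C@H](CC(C)C)O[Si](C(C)C)(C(C)C)C(C)C)ccc(O[Si](C(C)C)(C(C)C)C(C)C)c1CO[Si](C)(C)C(C)(C)C
F3 | step 12 | tert-butyl({2-methoxy-3-[(1S)-3-methyl-1-(triisopropylsilyloxy)butyl]-6-(triisopropylsilyloxy)phenyl}methoxy)dimethylsilane | COc1c([C@H](CC(C)C)O[Si](C(C)C)(C(C)C)C(C)C)ccc(O[Si](C(C)C)(C(C)C)C(C)C)c1CO[Si](C)(C)C(C)(C)C
F4 | step 12 | 2-(tert-butyldimethylsilyloxymethyl)-3-methoxy-4-[(1S)-3-methyl-1-(triisopropylsilyloxy)butyl]phenol | COc1c([C@H](CC(C)C)O[Si](C(C)C)(C(C)C)C(C)C)ccc(O)c1CO[Si](C)(C)C(C)(C)C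
F5 | step 12 | 1-fluoro-2-(4-methoxybenzyloxy)-4-methylbenzene | COc1ccc(COc2cc(C)ccc2F)cc1
F6 | step 12 | 2-fluoro-3-(4-methoxybenzyloxy)-5-methylbenzaldehyde | COc1ccc(COc2cc(C)cc(C=O)c2F)cc1
F7 | step 12 | 2-{2-(tert-butyldimethylsilyloxymethyl)-3-methoxy-4-[(1S)-3-methyl-1-(triisopropylsilyloxy)butyl]phenoxy}-3-(4-methoxybenzyloxy)-5-methylbenzaldehyde | COc1c([C@H](CC(C)C)O[Si](C(C)C)(C(C)C)C(C)C)ccc(Oc2c(OCc3ccc(OC)cc3)cc(C)cc2C=O)c1CO[Si](C)(C)C(C)(C)C
F8 | step 10 | 2-(1,3-dioxolan-2-yl)-6-(4-methoxybenzyloxy)-4-methylphenol | COc1ccc(COc2cc(C)cc(C3OCCO3)c2O)cc1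
F9 | step 10 | tert-butyl[(3,3-dibromoprop-2-enyl)oxy]dimethylsilane | BrC(Br)=CCO[Si](C)(C)C(C)(C)C
F10 | step 10 | tert-butyl{[(Z)-3-bromo-3-[2-(1,3-dioxolan-2-yl)-6-(4-methoxybenzyloxy)-4-methylphenoxy]prop-2-enyl]oxy}dimethylsilane | CC(C)(C)[Si](C)(C)OC/C=C(\Br)Oc1c(OCc2ccc(OC)cc2)cc(C)cc1C1OCCO1
F11 | step 20 | 6-{2-hydroxy-4-methyl-6-[(E)-3-oxobut-1-enyl]phenoxy}-2-methoxy-3-[(1S)-3-methyl-1-(triisopropylsilyloxy)butyl]benzoic acid | COc1c([C@H](CC(C)C)O[Si](C(C)C)(C(C)C)C(C)C)ccc(Oc2c(O)cc(C)cc2/C=C/C(C)=O)c1C(=O)O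
F12 | step 20 | 6-{2-hydroxy-4-methyl-6-[(E)-3-oxobut-1-enyl]phenoxy}-3-[(1S)-1-hydroxy-3-methylbutyl]-2-methoxybenzoic acid | COc1c([C@H](CC(C)C)O)ccc(Oc2c(O)cc(C)cc2/C=C/C(C)=O)c1C(=O)O
F13 | step 20 | 6-{2-acetoxy-4-methyl-6-[(E)-3-oxobut-1-enyl]phenoxy}-3-[(1S)-1-acetoxy-3-methylbutyl]-2-methoxybenzoic acid | COc1c([C@H](CC(C)C)OC(C)=O)ccc(Oc2c(OC(C)=O)cc(C)cc2/C=C/C(C)=O)c1C(=O)O
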